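**Retrosynthetic overview**
- Last bond: C3''–C4'' of the diene by Suzuki coupling of a ring-A (E)-alkenyl boronate with a core (Z)-alkenyl iodide; no protecting group is left at the end.
- Core: the two oxirane C–O bonds are the key disconnection. A hydroxyl-directed nucleophilic epoxidation of a 2-(1-hydroxyalkyl)-p-benzoquinone (new) is followed by reduction of both carbonyls on the epoxide face, so all four ring stereocentres derive from the side-chain carbinol.
- Quinone from CAN oxidation of a dimethoxyarene; carbinol from catalytic asymmetric propynylation of 2,5-dimethoxyterephthalaldehyde; (Z)-iodoalkene by Red-Al/I2.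
- Ring A: Shi epoxidation of geranyl acetate, Ti(III) radical cyclization, exo-alkene epoxidation/LiAlH4 (tertiary alcohol), oxidation, Takai–Utimoto olefination.
- Ring order: ring A is the only carbocycle built (cyclization); the core six-membered ring is a purchased arene that is dearomatized; the oxirane is closed in the key step.

Assumption: the SMILES is read literally, so the trisubstituted side-chain alkene has the carbinol carbon and the vinyl group cis (2Z) and the disubstituted one is E. The ProPhenol antipode in step 7 is the one that gives Si-face addition (S carbinol); its sense must be confirmed by Mosher analysis.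

**Route**

Step 1
Reactants: 1 geranyl acetate
Product: 2 (2E)-5-[(2R)-3,3-dimethyloxiran-2-yl]-3-methylpent-2-en-1-yl acetate
Conditions: D-fructose-derived Shi ketone (30 mol %), Oxone, K2CO3, Bu4NHSO4, MeCN/DMM–aq. borate buffer, 0 °C
Reagents that add atoms: Oxone (potassium peroxymonosulfate), [K+].[O-]S(=O)(=O)OO
Why: Shi asymmetric epoxidation (dioxirane, spiro transition state) attacks the electron-richer 6,7-olefin because the 2,3-olefin is deactivated by the allylic acetate, and the D-fructose ketone gives the (R)-epoxide that becomes the ring-A secondary carbinol.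

Step 2
Reactants: 2 (R)-6,7-epoxygeranyl acetate
Product: 4 [(1S,3R)-3-hydroxy-2,2-dimethyl-6-methylidenecyclohexyl]methyl acetate, via TMS ether 3 (not isolated)
Conditions: Cp2TiCl2 (20 mol %), Mn, TMSCl, 2,4,6-collidine, THF, rt; then 1 M HCl
Reagents that add atoms: chlorotrimethylsilane, C[Si](C)(C)Cl (its silyl group stays only in 3)
Why: Ti(III)-mediated reductive epoxide opening (Nugent–RajanBabu type, catalytic variant) gives the tertiary radical, whose 6-endo cyclization through a chair with OTi and CH2OAc equatorial sets the ring CH cis to the carbinol oxygen, and Ti–H loss leaves the exocyclic alkene.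

Step 3
Reactants: 4 exo-methylene alcohol
Product: 5 [(3R,4S,6R)-6-hydroxy-5,5-dimethyl-1-oxaspiro[2.5]octan-4-yl]methyl acetate
Conditions: mCPBA, NaHCO3, CH2Cl2, 0 °C
Reagents that add atoms: mCPBA, OOC(=O)c1cccc(Cl)c1
Why: Prilezhaev epoxidation occurs from the equatorial side because the axial side is blocked by the syn-axial methyl of the gem-dimethyl carbon, so the new C–O bond is equatorial and trans to the acetoxymethyl arm.

Step 4
Reactants: 5 spiro-epoxide
Product: 6 (1R,2S,4R)-2-(hydroxymethyl)-1,3,3-trimethylcyclohexane-1,4-diol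
Conditions: LiAlH4, THF, 0 °C to rt
Reagents that add atoms: none
Why: Hydride opens the epoxide by SN2 at its CH2 terminus, leaving the equatorial tertiary alcohol with an axial methyl (stereocentre untouched), and the same reagent reduces off the acetate.

Step 5
Reactants: 6 triol
Product: 7 (1R,3R,6R)-3,6-dihydroxy-2,2,6-trimethylcyclohexane-1-carbaldehyde
Conditions: TEMPO (10 mol %), PhI(OAc)2 (1.1 equiv), CH2Cl2, rt
Reagents that add atoms: none
Why: Oxoammonium (TEMPO/BAIB) oxidation is selective for the primary alcohol over the hindered secondary and the tertiary ones, and the equatorial aldehyde is the stable epimer.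

Step 6
Reactants: 7 hydroxy aldehyde; 8 2-(dichloromethyl)-4,4,5,5-tetramethyl-1,3,2-dioxaborolane
Product: 10 (1R,2R,4R)-1,3,3-trimethyl-2-[(E)-2-(4,4,5,5-tetramethyl-1,3,2-dioxaborolan-2-yl)ethenyl]cyclohexane-1,4-diol, via gem-dichromium boronate 9 (not isolated)
Conditions: CrCl2 (8 equiv), LiI (4 equiv), THF, rt
Reagents that add atoms: chromium(II) chloride, Cl[Cr]Cl (chromium stays only in 9)
Why: Takai–Utimoto boryl olefination adds the gem-dichromium reagent to the aldehyde and eliminates anti to give the (E)-alkenyl boronate; free hydroxyls are tolerated.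

Step 7
Reactants: 11 2,5-dimethoxyterephthalaldehyde (2.5 equiv, excess recovered); 12 propyne
Product: 14 4-[(1S)-1-hydroxybut-2-yn-1-yl]-2,5-dimethoxybenzaldehyde, via alkynylzinc 13 (not isolated)
Conditions: Me2Zn, ProPhenol (10 mol %, antipode giving Si-face addition), Ph3PO (20 mol %), toluene, 0 °C
Reagents that add atoms: dimethylzinc, C[Zn]C (methylzinc stays only in 13)
Why: Trost dinuclear zinc–ProPhenol alkynylation of an aryl aldehyde sets the (S)-carbinol by catalyst-controlled Si-face attack, and the excess of the symmetric dialdehyde limits the reaction to mono-addition.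

Step 8
Reactants: 14 propargylic alcohol aldehyde
Product: 16 (1S,2Z)-1-[4-(hydroxymethyl)-2,5-dimethoxyphenyl]-3-iodobut-2-en-1-ol, via cyclic alkenylalanate 15 (not isolated)
Conditions: Red-Al (3.5 equiv), THF, 0 °C to rt; then I2, −78 to 0 °C
Reagents that add atoms: iodine, II; Red-Al, [Na+].COCCO[AlH2-]OCCOC (aluminium and its ligands stay only in 15)
Why: Red-Al reduces the aldehyde and trans-hydroaluminates the propargylic alkoxide through a five-membered alkoxyalanate that places Al on the distal carbon cis to the carbinol, and iodinolysis with retention gives the (Z)-iodoalkene.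

Step 9
Reactants: 16 iodo diol
Product: 17 {4-[(1S,2Z)-1-hydroxy-3-iodobut-2-en-1-yl]-2,5-dimethoxyphenyl}methyl 2,2-dimethylpropanoate
Conditions: PivCl (1.05 equiv), pyridine, CH2Cl2, −20 °C
Reagents that add atoms: pivaloyl chloride, CC(C)(C)C(=O)Cl
Why: Selective acylation of the unhindered primary benzylic alcohol removes the competing directing hydroxyl for step 11, and the ester is later cleaved by the reductant of step 12.

Step 10
Reactants: 17 dimethoxyarene pivalate
Product: 18 {4-[(1S,2Z)-1-hydroxy-3-iodobut-2-en-1-yl]-3,6-dioxocyclohexa-1,4-dien-1-yl}methyl 2,2-dimethylpropanoate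
Conditions: CAN (2.5 equiv), MeCN/H2O, 0 °C, 15 min
Reagents that add atoms: water, O
Why: Ceric ammonium nitrate oxidative demethylation of a hydroquinone dimethyl ether gives the p-quinone (water supplies the carbonyl oxygens), and benzylic carbinols, esters and iodoalkenes tolerate the brief treatment.

Step 11
Reactants: 18 hydroxyalkyl quinone
Product: 19 [(1R,6S)-6-[(1S,2Z)-1-hydroxy-3-iodobut-2-en-1-yl]-2,5-dioxo-7-oxabicyclo[4.1.0]hept-3-en-3-yl]methyl 2,2-dimethylpropanoate
Conditions: t-BuOOH (1.05 equiv), LiHMDS (1.0 equiv), toluene/THF (0.01 M), −78 to −30 °C; aq. NH4Cl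
Reagents that add atoms: tert-butyl hydroperoxide, CC(C)(C)OO
Why: Proposed new method: a substrate-bound lithium tert-butylperoxide (nucleophilic, Weitz–Scheffer type) is delivered from the side-chain carbinol oxygen through a six-membered Li-bridged transition state to the β-carbon of the hydroxyalkyl-bearing quinone C=C only, so the pivaloyloxymethyl-bearing C=C is untouched; with the carbinol H eclipsing the adjacent C=O (A1,3 minimum) the iodoalkenyl group lies on the far face and oxygen enters syn to the carbinol C–O bond, giving the erythro epoxy alcohol (both oxirane stereocentres), and enolate closure expels t-BuOLi; the closest known reactions are the tartrate-mediated hydroxyl-directed nucleophilic epoxidation of hydroxymethyl quinone monoketals and the alkoxide-directed t-BuOOLi epoxidation of α-(hydroxyalkyl) enones, neither shown on a free p-benzoquinone with site selection between its two C=C bonds.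

Step 12
Reactants: 19 epoxyquinone
Product: 20 (1S,2S,5R,6S)-1-[(1S,2Z)-1-hydroxy-3-iodobut-2-en-1-yl]-4-(hydroxymethyl)-7-oxabicyclo[4.1.0]hept-3-ene-2,5-diol
Conditions: DIBAL-H (8 equiv), CH2Cl2/toluene, −78 to −40 °C; Rochelle salt
Reagents that add atoms: none
Why: DIBAL-H 1,2-reduction with aluminium bound to the oxirane oxygen delivers hydride to both flanking carbonyls on the epoxide face (the other face of the carbonyl next to the quaternary carbon is also shielded by the aluminated side chain), so both new carbinols are anti to the oxirane and cis to each other; excess reagent cleaves the pivalate.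

Step 13
Reactants: 20 core (Z)-alkenyl iodide; 10 ring-A (E)-alkenyl boronate
Product: 21 target
Conditions: Pd(dppf)Cl2 (10 mol %), AsPh3 (20 mol %), Cs2CO3, DMF/THF/H2O, rt
Reagents that add atoms: none
Why: Suzuki–Miyaura coupling proceeds with retention at both sp2 carbons and so gives the (2Z,4E)-diene directly, and the mild carbonate conditions tolerate the epoxy polyol.

**Compound list**

1 | geranyl acetate | CC(=O)OC/C=C(\C)CCC=C(C)C | starting material
2 | (2E)-5-[(2R)-3,3-dimethyloxiran-2-yl]-3-methylpent-2-en-1-yl acetate | CC(=O)OC/C=C(\C)CC[C@H]1OC1(C)C | intermediate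
3 | [(1S,3R)-2,2-dimethyl-6-methylidene-3-(trimethylsilyloxy)cyclohexyl]methyl acetate | CC(=O)OC[C@@H]1C(C)(C)[C@H](O[Si](C)(C)C)CCC1=C | intermediate (not isolated)
4 | [(1S,3R)-3-hydroxy-2,2-dimethyl-6-methylidenecyclohexyl]methyl acetate | CC(=O)OC[C@@H]1C(C)(C)[C@H](O)CCC1=C | intermediate
5 | [(3R,4S,6R)-6-hydroxy-5,5-dimethyl-1-oxaspiro[2.5]octan-4-yl]methyl acetate | CC(=O)OC[C@@H]1C(C)(C)[C@H](O)CC[C@]12CO2 | intermediate
6 | (1R,2S,4R)-2-(hydroxymethyl)-1,3,3-trimethylcyclohexane-1,4-diol | OC[C@@H]1C(C)(C)[C@H](O)CC[C@@]1(C)O | intermediate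
7 | (1R,3R,6R)-3,6-dihydroxy-2,2,6-trimethylcyclohexane-1-carbaldehyde | O=C[C@@H]1C(C)(C)[C@H](O)CC[C@@]1(C)O | intermediate
8 | 2-(dichloromethyl)-4,4,5,5-tetramethyl-1,3,2-dioxaborolane | CC1(C)OB(C(Cl)Cl)OC1(C)C | starting material
9 | [(4,4,5,5-tetramethyl-1,3,2-dioxaborolan-2-yl)methylidene]bis(dichlorochromium) | CC1(C)OB(C([Cr](Cl)Cl)[Cr](Cl)Cl)OC1(C)C | intermediate (not isolated)
10 | (1R,2R,4R)-1,3,3-trimethyl-2-[(E)-2-(4,4,5,5-tetramethyl-1,3,2-dioxaborolan-2-yl)ethenyl]cyclohexane-1,4-diol | CC1(C)OB(/C=C/[C@@H]2C(C)(C)[C@H](O)CC[C@@]2(C)O)OC1(C)C | intermediate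
11 | 2,5-dimethoxyterephthalaldehyde | COc1cc(C=O)c(OC)cc1C=O | starting material
12 | propyne | CC#C | starting material
13 | methyl(prop-1-yn-1-yl)zinc | C[Zn]C#CC | intermediate (not isolated)
14 | 4-[(1S)-1-hydroxybut-2-yn-1-yl]-2,5-dimethoxybenzaldehyde | CC#C[C@H](O)c1cc(OC)c(C=O)cc1OC | intermediate
15 | disodium alkoxy(alkenyl)aluminate from trans-hydroalumination (2,5-dihydro-1,2-oxaluminole ate complex; benzylic oxygen as hydridoaluminate) | [Na+].[Na+].COCCO[Al-]1(OCCOC)O[C@@H](C=C1C)c1cc(OC)c(CO[AlH-](OCCOC)OCCOC)cc1OC | intermediate (not isolated)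
16 | (1S,2Z)-1-[4-(hydroxymethyl)-2,5-dimethoxyphenyl]-3-iodobut-2-en-1-ol | CC(/I)=C/[C@H](O)c1cc(OC)c(CO)cc1OC | intermediate
17 | {4-[(1S,2Z)-1-hydroxy-3-iodobut-2-en-1-yl]-2,5-dimethoxyphenyl}methyl 2,2-dimethylpropanoate | CC(/I)=C/[C@H](O)c1cc(OC)c(COC(=O)C(C)(C)C)cc1OC | intermediate
18 | {4-[(1S,2Z)-1-hydroxy-3-iodobut-2-en-1-yl]-3,6-dioxocyclohexa-1,4-dien-1-yl}methyl 2,2-dimethylpropanoate | CC(/I)=C/[C@H](O)C1=CC(=O)C(COC(=O)C(C)(C)C)=CC1=O | intermediate
19 | [(1R,6S)-6-[(1S,2Z)-1-hydroxy-3-iodobut-2-en-1-yl]-2,5-dioxo-7-oxabicyclo[4.1.0]hept-3-en-3-yl]methyl 2,2-dimethylpropanoate | CC(/I)=C/[C@H](O)[C@]12O[C@H]1C(=O)C(COC(=O)C(C)(C)C)=CC2=O | intermediate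
20 | (1S,2S,5R,6S)-1-[(1S,2Z)-1-hydroxy-3-iodobut-2-en-1-yl]-4-(hydroxymethyl)-7-oxabicyclo[4.1.0]hept-3-ene-2,5-diol | CC(/I)=C/[C@H](O)[C@]12O[C@H]1[C@H](O)C(CO)=C[C@@H]2O | intermediate
21 | (1R,2S,5R,6S)-1-[(1S,2Z,4E)-5-[(1R,3R,6R)-3,6-dihydroxy-2,2,6-trimethylcyclohexyl]-1-hydroxy-3-methylpenta-2,4-dien-1-yl]-4-(hydroxymethyl)-7-oxabicyclo[4.1.0]hept-3-ene-2,5-diol | CC(=C/[C@H](O)[C@]12O[C@H]1[C@H](O)C(CO)=C[C@@H]2O)/C=C/[C@@H]1C(C)(C)[C@H](O)CC[C@@]1(C)O | target

**Totals and risks**

Total step count: 13. Longest linear sequence: 7 steps (7–12, then 13; the ring-A branch 1–6, then 13, is equally long).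

Steps most likely to fail:

Step 11 (the proposed directed epoxidation; risks are attack on the in-plane chelated conformer giving the threo isomer, and base-induced redox isomerization of the quinone carbinol). The fallback uses known reaction types; it sets out from 17 and returns at 19. Anodic oxidation of 17 in methanol (Pt anode, LiClO4, 2,6-lutidine, 0 °C) gives the quinone bis(dimethyl ketal) {4-[(1S,2Z)-1-hydroxy-3-iodobut-2-en-1-yl]-3,3,6,6-tetramethoxycyclohexa-1,4-dien-1-yl}methyl 2,2-dimethylpropanoate F2. Its carbinol then directs a vanadium-catalysed electrophilic epoxidation (VO(acac)2, t-BuOOH, CH2Cl2), for which the A1,2-controlled erythro preference of 1-cycloalkenyl carbinols is established, to give the epoxy bisketal [(1R,6S)-6-[(1S,2Z)-1-hydroxy-3-iodobut-2-en-1-yl]-2,2,5,5-tetramethoxy-7-oxabicyclo[4.1.0]hept-3-en-3-yl]methyl 2,2-dimethylpropanoate F3. Hydrolysis of both ketals (wet montmorillonite K10 or aqueous TFA) gives 19.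

Step 12 (the facial sense at the carbonyl remote from the side chain rests on aluminium–oxirane coordination and is the least certain stereocentre). The fallback sets out from 19 and returns at 20. Reagent-controlled CBS reduction ((R)-Me-CBS, catecholborane, toluene, −78 °C) treats the quaternary oxirane carbon at one carbonyl and the substituted vinyl carbon at the other as the large groups, so the same catalyst attacks both from the epoxide face and gives the diol pivalate [(1S,2R,5S,6S)-2,5-dihydroxy-6-[(1S,2Z)-1-hydroxy-3-iodobut-2-en-1-yl]-7-oxabicyclo[4.1.0]hept-3-en-3-yl]methyl 2,2-dimethylpropanoate F4. K2CO3 in methanol then removes the pivalate to give 20.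

Step 6 (chromium olefination of a very hindered β-hydroxy aldehyde flanked by two quaternary carbons). The fallback sets out from 7 and returns at 10. Colvin homologation of 7 with lithiated trimethylsilyldiazomethane (THF, −78 to 0 °C) gives the terminal alkyne (1R,2R,4R)-2-ethynyl-1,3,3-trimethylcyclohexane-1,4-diol F1. Cp2Zr(H)Cl-catalysed syn-hydroboration of this alkyne with pinacolborane gives 10.

Further compounds
F1 | step 6 | (1R,2R,4R)-2-ethynyl-1,3,3-trimethylcyclohexane-1,4-diol | C#C[C@@H]1C(C)(C)[C@H](O)CC[C@@]1(C)O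
F2 | step 11 | {4-[(1S,2Z)-1-hydroxy-3-iodobut-2-en-1-yl]-3,3,6,6-tetramethoxycyclohexa-1,4-dien-1-yl}methyl 2,2-dimethylpropanoate | CC(/I)=C/[C@H](O)C1=CC(OC)(OC)C(COC(=O)C(C)(C)C)=CC1(OC)OC
F3 | step 11 | [(1R,6S)-6-[(1S,2Z)-1-hydroxy-3-iodobut-2-en-1-yl]-2,2,5,5-tetramethoxy-7-oxabicyclo[4.1.0]hept-3-en-3-yl]methyl 2,2-dimethylpropanoate | CC(/I)=C/[C@H](O)[C@]12O[C@H]1C(OC)(OC)C(COC(=O)C(C)(C)C)=CC2(OC)OC
F4 | step 12 | [(1S,2R,5S,6S)-2,5-dihydroxy-6-[(1S,2Z)-1-hydroxy-3-iodobut-2-en-1-yl]-7-oxabicyclo[4.1.0]hept-3-en-3-yl]methyl 2,2-dimethylpropanoate | CC(/I)=C/[C@H](O)[C@]12O[C@H]1[C@H](O)C(COC(=O)C(C)(C)C)=C[C@@H]2O
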